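**Retrosynthetic overview**
1. The target comes from SeO2 hydroxylation of the C14 methyl of the 14-deoxy compound. That compound comes from vinylogous E1cB opening of a 4,5-epoxy-7(11)-en-6,12-olide, which frees C4–OH and creates C5=C6.
2. Both rings form in one flask. A Cr/Ni coupling of a tetrasubstituted (Z)-β-iodoenoate (C7) with an α,β-epoxy aldehyde (C6) closes the ten-membered ring first, and the resulting alkoxide then lactonises onto C12.
3. The linear precursor is built by a C2–C3 vinylogous Mukaiyama aldol (sets C2), an iminium epoxidation (sets C4), a C7–C8 propiolate alkynylation (sets C8), and an iodo-aldol with CH2O (sets C7=C11 and adds C13).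
4. The Z-C1=C10 olefin is bought in (Z)-3-methylpent-2-en-4-yn-1-ol, and the angelate comes from angelic acid.

Assumption: atom labels C1–C15 follow germacrane numbering (lactone O on C6, C12 = lactone C=O, C13 = CH2OAc, C14 = CH2OH, C15 = methyl on C4). Compound 1 is taken as a bulk vitamin A intermediate.

**Step 1**
Reactants: 1 (Z)-3-methylpent-2-en-4-yn-1-ol
Product: 2 TBS ether of 1
Conditions: TBSCl, imidazole, DMF, 0 °C to rt
Reagents that add atoms: tert-butyldimethylsilyl chloride CC(C)(C)[Si](C)(C)Cl
Why: Corey silylation of the primary allylic alcohol masks C2–OH so that the later C8 carbinol cannot close onto C2, and the Z-olefin is untouched.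

**Step 2**
Reactants: 2 TBS ether of 1
Product: 3 (Z)-5-(TBSO)-3-methylpent-3-enal (C8 aldehyde)
Conditions: CpRu(MeCN)3PF6 (2 mol %), 5,5'-bis(trifluoromethyl)-2,2'-bipyridine (2 mol %), H2O, NMP, 25 °C
Reagents that add atoms: water O
Why: Ruthenium-vinylidene anti-Markovnikov alkyne hydration runs at neutral pH and room temperature, so the terminal alkyne becomes the C8 aldehyde without moving the β,γ-olefin into conjugation or changing its Z geometry.

**Step 3**
Reactants: 3 (Z)-5-(TBSO)-3-methylpent-3-enal; 4 methyl propiolate
Product: 5 methyl (4S,6Z)-8-(TBSO)-4-hydroxy-6-methyloct-6-en-2-ynoate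
Conditions: Me2Zn, ProPhenol ligand (20 mol %, enantiomer giving Re-face attack), Ph3PO (40 mol %), toluene, 4 °C, slow addition of 3
Reagents that add atoms: none
Why: In the Trost ProPhenol asymmetric alkynylation the dinuclear zinc catalyst binds aldehyde and zinc propiolate together and delivers the alkynyl group to the Re face, which sets C8 as S, while slow addition in a weakly basic medium limits enolisation of 3.

**Step 4**
Reactants: 5 methyl (4S,6Z)-8-(TBSO)-4-hydroxy-6-methyloct-6-en-2-ynoate; 6 formaldehyde (cracked paraformaldehyde)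
Product: 7 methyl (2Z,4S,6Z)-8-(TBSO)-4-hydroxy-2-(hydroxymethyl)-3-iodo-6-methylocta-2,6-dienoate
Conditions: Et2AlI (2.2 equiv), CH2Cl2, −78 to −20 °C; CH2O (g), −78 °C; Rochelle salt/NaHCO3
Reagents that add atoms: diethylaluminium iodide CC[Al](I)CC
Why: Proposed new method: the first Et2AlI turns C8–OH into an aluminium alkoxide and the second adds iodide to C7 (Kishi–Taniguchi iodo-aldol, the β-iodo Morita–Baylis–Hillman reaction) to give the β-iodo allenolate, after which formaldehyde bound to the C8–O–Al centre is handed to C11 from the C8 side of the allenolate plane, anti to iodine, so that C13 ends cis to C8 and iodine cis to the ester (Z); the closest known reactions are the Z-selective Et2AlI, MgI2 and TMSI iodo-aldol reactions of propiolates, and any wrong isomer betrays itself by lactonising onto C8–OH.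

**Step 5**
Reactants: 7 iodo diol
Product: 8 methyl (2Z,4S,6Z)-2-(acetoxymethyl)-8-(TBSO)-4-hydroxy-3-iodo-6-methylocta-2,6-dienoate
Conditions: AcCl (1.05 equiv), 2,4,6-collidine, CH2Cl2, −78 °C
Reagents that add atoms: acetyl chloride CC(=O)Cl
Why: The Yamamoto AcCl/collidine protocol acylates primary over secondary alcohols at low temperature, so only C13–OH is capped while the hindered C8–OH next to the iodoalkene stays free.

**Step 6**
Reactants: 8 C13 monoacetate; 9 angelic acid
Product: 11 C8 angelate of 8, via mixed anhydride 10 (not isolated)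
Conditions: 9, 2,4,6-Cl3C6H2COCl, Et3N, toluene, rt; then 8, 80 °C
Reagents that add atoms: none
Why: Yamaguchi-type mixed-anhydride esterification without DMAP is the established way to transfer an angeloyl group without leakage to tiglate, and since the C8–O bond is not broken, 8S is kept.

**Step 7**
Reactants: 11 C8 angelate
Product: 12 methyl (2Z,4S,6Z)-2-(acetoxymethyl)-4-(angeloyloxy)-3-iodo-6-methyl-8-oxoocta-2,6-dienoate (Z-enal)
Conditions: DDQ, CH2Cl2/pH 7 buffer, rt
Reagents that add atoms: none
Why: In the Paterson DDQ oxidation, hydride abstraction from the allylic silyl ether and hydrolysis of the silyloxocarbenium ion give the enal in one step, and the neutral buffer keeps the Z-enal, the esters and the vinyl iodide intact.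

**Step 8**
Reactants: 13 3-methylbut-2-enal (prenal)
Product: 14 (E)-1-(TBSO)-3-methylbuta-1,3-diene
Conditions: TBSOTf, Et3N, Et2O, 0 °C
Reagents that add atoms: tert-butyldimethylsilyl triflate CC(C)(C)[Si](C)(C)OS(=O)(=O)C(F)(F)F
Why: Soft γ-enolisation of prenal gives the E-silyl dienol ether, which is the C3–C6/C15 nucleophile.

**Step 9**
Reactants: 12 Z-enal; 14 silyl dienol ether
Product: 15 methyl (2Z,4S,6Z,8S,10E)-2-(acetoxymethyl)-4-(angeloyloxy)-8-hydroxy-3-iodo-6,10-dimethyl-12-oxododeca-2,6,10-trienoate
Conditions: B-phenyl-oxazaborolidinone from N-tosyl-tryptophan and PhBCl2 (50 mol %, enantiomer shielding the Re face), iPrOH, EtCN, −78 °C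
Reagents that add atoms: none
Why: In the Kalesse enantioselective vinylogous Mukaiyama aldol of an aldehyde-derived dienolate, the boron Lewis acid binds enal 12 and the dienol ether attacks through its γ-carbon on the Si face, which sets C2 as S and gives the E-enal directly at the aldehyde oxidation level.

**Step 10**
Reactants: 15 hydroxy enal
Product: 16 C2 acetate of 15
Conditions: Ac2O, pyridine, DMAP (cat.), CH2Cl2, 0 °C
Reagents that add atoms: acetic anhydride CC(=O)OC(C)=O
Why: DMAP-catalysed acetylation of the only free hydroxyl touches no stereocentre.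

**Step 11**
Reactants: 16 acetoxy enal
Product: 17 (4R)-trans-4,5-epoxy aldehyde (10R,11S in chain numbering)
Conditions: tBuOOH, bis[3,5-bis(trifluoromethyl)benzyl]ammonium TRIP phosphate (10 mol %, enantiomer giving 4R), dioxane, 35 °C
Reagents that add atoms: tert-butyl hydroperoxide CC(C)(C)OO
Why: List's counteranion-directed iminium (Weitz–Scheffer type) epoxidation, made for β,β-disubstituted enals, touches only the enal; the enantio-determining peroxide addition to C4 sets 4R under catalyst control, and ring closure gives mainly the trans-epoxide, whose C5 centre is erased later.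

**Step 12 (key step)**
Reactants: 17 epoxy aldehyde iodoenoate
Product: 19 (2S,4R,8S)-2,13-diacetoxy-8-angeloyloxy-4,5-epoxygermacra-1(10)Z,7(11)-dien-6,12-olide (C6 epimers), via chromium alkoxide 18 (not isolated)
Conditions: CrCl2 (10 equiv), NiCl2 (1 mol % of Cr), DMSO/THF, 25 °C, syringe pump, 1 mM
Reagents that add atoms: none
Why: Proposed new method: zerovalent nickel inserts into the activated C7–I bond and transmetallation gives a configurationally stable alkenylchromium that adds to the C6 aldehyde (Nozaki–Hiyama–Kishi reaction), and because geometry is retained the new alkoxide sits cis to CO2Me and lactonises at once, so the ten-membered ring and the butenolide arise in one flask; the closest known reactions are NHK closures of ten-membered rings and the direct butenolide formation from (Z)-β-iodoacrylates and aldehydes, the Z-olefin and the trans-epoxide act as turn elements, and the C6 epimer ratio is irrelevant because C6 becomes sp2 in step 13.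

**Step 13**
Reactants: 19 epoxy butenolide
Product: 20 14-deoxy target (4-hydroxy-5-en-6,12-olide)
Conditions: DBU (20 mol %), Bu4NOAc (20 mol %), CH2Cl2, 0 °C
Reagents that add atoms: none
Why: In this biomimetic vinylogous E1cB reaction DBU removes the acidic γ-proton H6 and the 2-oxidofuran pushes open the C5–O bond, freeing the tertiary C4–OH with 4R untouched and creating C5=C6; the trans-epoxide holds C3 anti to C6, so only the conformer with C4 syn to C7 lets the short Z-olefin bridge reach C8, which gives the strain-poor cis,cis-cyclodeca-1,6-diene geometry of the target, and buffer acetate returns any C13 acetate lost by reversible elimination.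

**Step 14**
Reactants: 20 14-deoxy target
Product: 21 CNP0165707.1 (target)
Conditions: SeO2 (0.3 equiv), tBuOOH, CH2Cl2, 0 °C to rt
Reagents that add atoms: selenium dioxide O=[Se]=O (oxygen carrier); tert-butyl hydroperoxide CC(C)(C)OO (terminal oxidant)
Why: Sharpless SeO2/tBuOOH allylic hydroxylation (ene reaction, then [2,3]-shift) attacks the only electron-rich olefin C1=C10 at its disubstituted end, and the [2,3]-shift can rebuild the in-ring Z-olefin only when oxygen goes to the exocyclic methyl C14, as in the known oxidation of parthenolide to melampomagnolide B; the conjugated olefins and the esters are inert.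

**Compound list**
1 | (Z)-3-methylpent-2-en-4-yn-1-ol | OC/C=C(/C)C#C | starting material
2 | TBS ether of 1 | CC(C)(C)[Si](C)(C)OC/C=C(/C)C#C | intermediate
3 | (Z)-5-(TBSO)-3-methylpent-3-enal | O=CC/C(C)=C\CO[Si](C)(C)C(C)(C)C | intermediate
4 | methyl propiolate | COC(=O)C#C | starting material
5 | methyl (4S,6Z)-8-(TBSO)-4-hydroxy-6-methyloct-6-en-2-ynoate | COC(=O)C#C[C@@H](O)C/C(C)=C\CO[Si](C)(C)C(C)(C)C | intermediate
6 | formaldehyde | C=O | starting material
7 | (2Z,4S,6Z)-iodo diol | COC(=O)/C(CO)=C(\I)[C@@H](O)C/C(C)=C\CO[Si](C)(C)C(C)(C)C | intermediate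
8 | C13 monoacetate | COC(=O)/C(COC(C)=O)=C(\I)[C@@H](O)C/C(C)=C\CO[Si](C)(C)C(C)(C)C | intermediate
9 | angelic acid | C/C=C(/C)C(=O)O | starting material
10 | angelic 2,4,6-trichlorobenzoic anhydride | C/C=C(/C)C(=O)OC(=O)c1c(Cl)cc(Cl)cc1Cl | intermediate
11 | C8 angelate, C2 TBS ether | COC(=O)/C(COC(C)=O)=C(\I)[C@@H](OC(=O)/C(C)=C\C)C/C(C)=C\CO[Si](C)(C)C(C)(C)C | intermediate
12 | Z-enal iodoenoate | COC(=O)/C(COC(C)=O)=C(\I)[C@@H](OC(=O)/C(C)=C\C)C/C(C)=C\C=O | intermediate
13 | 3-methylbut-2-enal | CC(C)=CC=O | starting material
14 | (E)-1-(TBSO)-3-methylbuta-1,3-diene | C=C(C)/C=C/O[Si](C)(C)C(C)(C)C | intermediate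
15 | linear C15 hydroxy enal (2S,8S) | O=C/C=C(\C)C[C@H](O)/C=C(/C)C[C@H](OC(=O)/C(C)=C\C)/C(I)=C(\COC(C)=O)C(=O)OC | intermediate
16 | C2 acetate of 15 | O=C/C=C(\C)C[C@H](OC(C)=O)/C=C(/C)C[C@H](OC(=O)/C(C)=C\C)/C(I)=C(\COC(C)=O)C(=O)OC | intermediate
17 | (4R)-trans-epoxy aldehyde | O=C[C@H]1O[C@]1(C)C[C@H](OC(C)=O)/C=C(/C)C[C@H](OC(=O)/C(C)=C\C)/C(I)=C(\COC(C)=O)C(=O)OC | intermediate
18 | chromium alkoxide of the macrocyclic γ-hydroxy ester (drawn as the alcohol, C6 epimers) | OC1[C@H]2O[C@]2(C)C[C@H](OC(C)=O)/C=C(/C)C[C@H](OC(=O)/C(C)=C\C)/C1=C(\COC(C)=O)C(=O)OC | intermediate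
19 | 4,5-epoxy-1(10)Z,7(11)-dien-6,12-olide (C6 epimers) | O=C1OC2[C@H]3O[C@]3(C)C[C@H](OC(C)=O)/C=C(/C)C[C@H](OC(=O)/C(C)=C\C)C2=C1COC(C)=O | intermediate
20 | 14-deoxy target | C/C=C(/C)C(=O)O[C@H]1C/C(C)=C\[C@@H](OC(C)=O)C[C@@](C)(O)/C=C2/OC(=O)C(COC(C)=O)=C21 | intermediate
21 | CNP0165707.1 | C/C=C(/C)C(=O)O[C@H]1C/C(CO)=C\[C@@H](OC(C)=O)C[C@@](C)(O)/C=C2/OC(=O)C(COC(C)=O)=C21 | target

**Totals**
Total steps: 14. Longest linear sequence: 13 (steps 1–7 and 9–14; step 8 is a one-step side branch).

**Three steps most likely to fail**

Step 12 (macrocyclic Cr/Ni closure). The risks are the entropic cost of the ten-membered ring, reduction of the epoxy aldehyde by divalent chromium, and loss of the C8 angelate from the alkenyl metal. The fallback sets out from 16 and comes back at 19. The enal 16 itself is closed with CrCl2/NiCl2, so no epoxide meets divalent chromium and the flatter, sp2-rich chain folds more easily. This gives the (1(10)Z,4E)-trienolide F1, a melampolide-type ring. The epoxide is then installed on the ring with Shi's fructose-derived ketone (the enantiomer matched to 4R) and Oxone. This reagent should prefer the outward-facing E-trisubstituted C4=C5 over the Z-olefin shielded by the C2 acetate, and it delivers 19.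

Step 4 (directed iodo-aldol). The risks are simple hydroiodination and the wrong olefin geometry. The fallback sets out from 5 and comes back at 7. Piers' stannylcuprate Me3SnCu(SPh)Li (one extra equivalent for the hydroxyl) is added to ynoate 5 at −48 °C, where the adduct equilibrates to the isomer with tin cis to the ester. The bulky stannyl group then forces formaldehyde to enter anti to tin, giving the β-stannyl enoate F2. Iodine in CH2Cl2 replaces tin with retention and gives 7.

Step 13 (E1cB opening). The risks are the wrong C5=C6 geometry and loss of the C13 acetate from the oxidofuran. The fallback sets out from 19 and comes back at 20 by the Sharpless–Lauer sequence. PhSeNa (from PhSeSePh/NaBH4) opens the epoxide by SN2 attack at the secondary C5 to give the hydroxy selenide F3. H2O2 then gives the selenoxide F4, whose only β-hydrogen is H6 because C4 is quaternary, so syn-elimination must create C5=C6. The elimination is stereospecific, so the C6 epimers of 19 are separated first. The epimer used is the one in which H6 eclipses selenium while C4 eclipses C7. No base is present, so the C13 acetate stays.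

**Further compounds**
F1 | step 12 | (2S,8S)-2,13-diacetoxy-8-angeloyloxygermacra-1(10)Z,4E,7(11)-trien-6,12-olide | O=C1OC2/C=C(\C)C[C@H](OC(C)=O)/C=C(/C)C[C@H](OC(=O)/C(C)=C\C)C2=C1COC(C)=O
F2 | step 4 | methyl (4S,6Z)-8-(TBSO)-4-hydroxy-2-(hydroxymethyl)-6-methyl-3-(trimethylstannyl)octa-2,6-dienoate, tin cis to ester | COC(=O)/C(CO)=C(\[Sn](C)(C)C)[C@@H](O)C/C(C)=C\CO[Si](C)(C)C(C)(C)C
F3 | step 13 | 4-hydroxy-5-(phenylselanyl) lactone | O=C1OC2[C@H]([Se]c3ccccc3)[C@](C)(O)C[C@H](OC(C)=O)/C=C(/C)C[C@H](OC(=O)/C(C)=C\C)C2=C1COC(C)=O
F4 | step 13 | selenoxide of F3 | O=C1OC2[C@H]([Se](=O)c3ccccc3)[C@](C)(O)C[C@H](OC(C)=O)/C=C(/C)C[C@H](OC(=O)/C(C)=C\C)C2=C1COC(C)=O
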